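all flasks: second catalyst 1.8 mM; precatalyst 0.85 mM

| charge | substrate | reagent | temperature | remark | time |
|---|---|---|---|---|---|
| green | 0.050 M | 0.035 M | 90 °C | the very flask that is asked about, followed so far |  |
| ochre | 0.025 M | 0.035 M | 96 °C | run made earlier |  |
| flask | 0.050 M | 0.0350 M | 90 °C |  | 5.0 d |

| run | time / h | target / % | substrate / % |
|---|---|---|---|
| green | 8.00 | 0 | 88 |
| green | 25.0 | 11 | 28 |
| green | 40.0 | 17 | 8 |
| green | 72.0 | 18 | 0 |
| green | 96.0 | 16 | 0 |
| ochre | 1.33 | 0 | 99 |
| ochre | 2.50 | 2 | 96 |
| ochre | 5.00 | 2 | 87 |
| ochre | 10.0 | 3 | 53 |
| ochre | 20.0 | 12 | 11 |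

(scatter of a reading: 1.5 percentage points)

- target taken out counts as made
- "the catalyst" is free catalyst with its forms; second catalyst is a second catalyst
- additions bring no volume worth counting

- Tuesday's: at 5.0 d add second catalyst, 100 % of the amount charged, then wait 40 h
- Monday's: change nothing and wait 40 h more
- Thursday's: at 5.0 d take out 90 % of the target then present, then wait 40 h
- Wednesday's: at 5.0 d raise the temperature by 25 K, then wait 40 h
- Friday's: at 5.0 d add reagent, 50.0 % of the amount charged, then wait 40 h

- target, in percent of the substrate first charged, at 5.0 d
- what to do for the largest gain in target; "none" if nothing gains more than 2 percentage points (Tuesday's / Monday's / Thursday's / Wednesday's / Friday's / none)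
- target present, with what was taken out counted in, in percent of the substrate first charged, after Thursday's
- target present, with what was taken out counted in, in percent of the substrate first charged, after Friday's

Start from the leftover substrate in the green flask, which is the flask asked about: it reads 28 % at 25.0 h, 8 % at 40.0 h and 0 % at 72.0 h, while target reads 18 % and then 16 % at 96.0 h. That drop of 2 percentage points is narrowly smaller than the scatter of a difference between two readings, 2.1 points, so you can read no fade from it.

You therefore compare two times: how fast the feed empties, and how long you wait. In the green flask the substrate falls faster, in proportion per hour, from 25.0 h to 40.0 h than from 8.00 h to 25.0 h, so take that late pair, which reads 8.30 h. Call this the feed half-time, the time in which the substrate still present halves.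

The wait of 5.0 d is 14.5 feed half-times. Carried on from 40.0 h to 5.0 d, this estimate leaves substrate 0.0100 % in the green flask, far less than the margin of 2 points. My own reckoning is therefore the mean of the last two readings, 17.0 %, for now and after Thursday's and Friday's, with best none.

The forecast agrees on the choice but stands lower, saying “Target seems to fade slowly”: 15 % now, 14.8 % after Thursday's, 13 % after Friday's, best none.

The flask gives 19.1 % now, 19.1 % after Thursday's, 19.1 % after Friday's, best none; the forecast's Friday figure lies 6.1 points below.

    substrate + free catalyst → free catalyst + intermediate (k = 229 M⁻¹ h⁻¹, Ea = 85.0 kJ mol⁻¹)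
    reagent + second catalyst + intermediate → second catalyst + target (k = 402 M⁻² h⁻¹, Ea = 70.0 kJ mol⁻¹)
    intermediate → side product (k = 0.0919 h⁻¹, Ea = 110 kJ mol⁻¹)
    precatalyst → free catalyst (k = 0.0266 h⁻¹, Ea = 111 kJ mol⁻¹)
    (constants at 90 °C)

After 14.5 feed half-times, at 120 h, this flask holds substrate 0 % and intermediate 0 %. Intermediate's half-life by loss to side product is 7.5 h at 17.6 h, against a pseudo-first-order 27.4 h for turning into target at the charged amounts, and the flask ends with side product 80.9 % and target 19.1 %. The repeat at 65 °C has substrate 75.1 % at 120 h, which over that whole run means a feed half-time of 290 h, so it is 0.413 feed half-times in, with intermediate 16.5 % and target 3.52 %.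

Readings and results are calculated from invented constants; scatter was added.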